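**Retrosynthetic overview**
- Feature: in the 2,3-dihydrobenzofuran, O1 is bonded to C7a, and C7a is para to C5 (the carbon carrying the 3-hydroxypropyl chain) and next to the methoxy-bearing C7. With C5 at the aldehyde level, the benzo ring is a 4,5-dimethoxybenzaldehyde whose C4 methoxy group (future C7a) can leave in an SNAr reaction.
- Disconnection 1: O1–C7a, by attack of the C2 alkoxide on C7a with loss of methoxide. The C5 chain is grown afterwards from the formyl group (olefination, hydrogenation, reduction).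
- Disconnection 2: C2–C3, with both stereocentres, by an Evans syn-aldol reaction of an (S)-4-benzyloxazolidinone arylacetyl imide with O-benzylsyringaldehyde. The syn (1S,2R) open chain becomes the trans (2S,3R) ring.
- Disconnection 3: the aryl–CH2 bond of the arylacetic acid, by Pd-catalysed coupling of acetal-protected 5-bromoveratraldehyde with a Reformatsky reagent.
- Ring order: both benzene rings are bought; the dihydrofuran ring is the only ring made (step 9).

Key step: step 9

Assumption: 3-bromo-4,5-dimethoxybenzaldehyde (the O-methyl ether of 5-bromovanillin) and the THF solution of (2-ethoxy-2-oxoethyl)zinc bromide are taken as purchased; the zinc reagent is otherwise made from ethyl bromoacetate and activated zinc.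

**Route**

Step 1
Reactants: 1 3-bromo-4,5-dimethoxybenzaldehyde
Product: 2 2-(3-bromo-4,5-dimethoxyphenyl)-1,3-dioxolane
Conditions: ethylene glycol, TsOH·H2O (cat.), toluene, reflux, Dean–Stark
Reagents that add atoms: ethylene glycol, OCCO
Why: Acid-catalysed acetalisation with azeotropic removal of water masks the formyl group, which would otherwise react with the zinc enolate, the boron enolate and the borohydride of steps 2, 6 and 7.

Step 2
Reactants: 2 2-(3-bromo-4,5-dimethoxyphenyl)-1,3-dioxolane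
Product: 3 ethyl 2-[5-(1,3-dioxolan-2-yl)-2,3-dimethoxyphenyl]acetate
Conditions: BrZnCH2CO2Et (0.5 M in THF), Pd2(dba)3 (cat.), XPhos (cat.), THF, 60 °C
Reagents that add atoms: (2-ethoxy-2-oxoethyl)zinc bromide, CCOC(=O)C[Zn]Br
Why: Palladium-catalysed cross-coupling of a Reformatsky reagent with an aryl bromide (Negishi-type α-arylation of an ester zinc enolate) tolerates the acetal and the ortho methoxy group and should stop at the mono-arylated acetate.

Step 3
Reactants: 3 ethyl 2-[5-(1,3-dioxolan-2-yl)-2,3-dimethoxyphenyl]acetate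
Product: 4 2-[5-(1,3-dioxolan-2-yl)-2,3-dimethoxyphenyl]acetic acid
Conditions: LiOH·H2O, THF–H2O, rt; then 1 M HCl to pH 4, 0 °C, immediate extraction
Reagents that add atoms: lithium hydroxide, [Li+].[OH-]
Why: Saponification of the ethyl ester, in which the dioxolane is stable to the base and should survive the brief cold acidification to pH 4.

Step 4
Reactants: 4 2-[5-(1,3-dioxolan-2-yl)-2,3-dimethoxyphenyl]acetic acid; 5 (S)-4-benzyl-1,3-oxazolidin-2-one
Product: 7 (S)-4-benzyl-3-{2-[5-(1,3-dioxolan-2-yl)-2,3-dimethoxyphenyl]acetyl}-1,3-oxazolidin-2-one, via mixed pivalic anhydride 6 (not isolated)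
Conditions: PivCl, Et3N, THF, −20 °C; then 5, LiCl, −20 °C → rt
Reagents that add atoms: none
Why: N-Acylation of the oxazolidinone through the mixed pivalic anhydride (triethylamine–lithium chloride protocol), in which the hindered pivaloyl carbonyl directs attack to the arylacetyl carbonyl.

Step 5
Reactants: 8 syringaldehyde (4-hydroxy-3,5-dimethoxybenzaldehyde)
Product: 9 4-benzyloxy-3,5-dimethoxybenzaldehyde
Conditions: BnBr, K2CO3, DMF, 60 °C
Reagents that add atoms: benzyl bromide, BrCc1ccccc1
Why: Williamson etherification protects the phenol as a benzyl ether that is stable to the boron enolate, hydride and alkoxide steps and is removed later by hydrogenolysis.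

Step 6
Reactants: 7 (S)-4-benzyl-3-{2-[5-(1,3-dioxolan-2-yl)-2,3-dimethoxyphenyl]acetyl}-1,3-oxazolidin-2-one; 9 4-benzyloxy-3,5-dimethoxybenzaldehyde
Product: 12 (S)-4-benzyl-3-[(2S,3S)-3-(4-benzyloxy-3,5-dimethoxyphenyl)-2-[5-(1,3-dioxolan-2-yl)-2,3-dimethoxyphenyl]-3-hydroxypropanoyl]-1,3-oxazolidin-2-one, via boron enolate 10 (not isolated), via boron aldolate 11 (not isolated)
Conditions: Bu2BOTf, i-Pr2NEt, CH2Cl2, −78 → 0 °C; then 9, −78 → 0 °C; then pH 7 buffer, MeOH, 30% H2O2, 0 °C
Reagents that add atoms: none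
Why: Evans syn-aldol reaction, in which the (Z)-dibutylboron enolate reacts through a chair Zimmerman–Traxler transition state on the enolate face away from the C4 benzyl group of the auxiliary, which should set both stereocentres as (2S,3S).

Step 7
Reactants: 12 (S)-4-benzyl-3-[(2S,3S)-3-(4-benzyloxy-3,5-dimethoxyphenyl)-2-[5-(1,3-dioxolan-2-yl)-2,3-dimethoxyphenyl]-3-hydroxypropanoyl]-1,3-oxazolidin-2-one
Product: 14 3-[(1S,2R)-1-(4-benzyloxy-3,5-dimethoxyphenyl)-1,3-dihydroxypropan-2-yl]-4,5-dimethoxybenzaldehyde, via diol acetal 13 (not isolated)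
Conditions: LiBH4, MeOH (1 equiv), THF, 0 °C; aq NH4Cl (destroys excess hydride); then 1 M HCl, THF–H2O, rt
Reagents that add atoms: water, O
Why: Reductive cleavage of the N-acyloxazolidinone by lithium borohydride gives the primary alcohol without touching either stereocentre, and once the hydride is destroyed the aqueous acid should hydrolyse the aryl dioxolane far faster than it ionises the benzylic alcohol.

Step 8
Reactants: 14 3-[(1S,2R)-1-(4-benzyloxy-3,5-dimethoxyphenyl)-1,3-dihydroxypropan-2-yl]-4,5-dimethoxybenzaldehyde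
Product: 15 3-[(1S,2R)-1-(4-benzyloxy-3,5-dimethoxyphenyl)-1-hydroxy-3-(trityloxy)propan-2-yl]-4,5-dimethoxybenzaldehyde
Conditions: TrCl, Et3N, DMAP (cat.), CH2Cl2, rt
Reagents that add atoms: trityl chloride, ClC(c1ccccc1)(c1ccccc1)c1ccccc1
Why: Tritylation is selective for the primary hydroxyl group over the hindered secondary benzylic one and gives an ether that is inert to alkoxide and cannot migrate.

Step 9
Reactants: 15 3-[(1S,2R)-1-(4-benzyloxy-3,5-dimethoxyphenyl)-1-hydroxy-3-(trityloxy)propan-2-yl]-4,5-dimethoxybenzaldehyde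
Product: 17 (2S,3R)-2-(4-benzyloxy-3,5-dimethoxyphenyl)-7-methoxy-3-(trityloxymethyl)-2,3-dihydro-1-benzofuran-5-carbaldehyde, via potassium alkoxide 16 (not isolated)
Conditions: KH (1.05 equiv), 18-crown-6, THF (0.01 M), argon, 0 → 60 °C; then aq NH4Cl
Reagents that add atoms: none
Why: Proposed new method: deprotonation gives the secondary alkoxide 16, which should add to C7a (C4 of the benzaldehyde ring, para to the formyl group) in a 5-exo-trig sense to give a Meisenheimer anion with its charge on the formyl oxygen, and loss of methoxide then restores the arene and closes the dihydrofuran ring (addition–elimination, SNAr). The closest known reactions are alkoxy-for-methoxy exchange on aryl methyl ethers bearing an ortho- or para-nitro, cyano or carbonyl group, and the closure of alkoxides onto 2-fluoroarenes to give 2,3-dihydrobenzofurans; a formyl group as the only activator for an intramolecular methoxide displacement is the untested part. The C7a methoxy group is flanked by the C7 methoxy group and the side chain, so it is twisted out of conjugation, which should raise the electrophilicity of C7a and make this group the one that leaves. No stereocentre is formed: the C2–O bond and all bonds at C3 stay intact, so the syn (1S,2R) configuration of 15 is carried over as the trans (2S,3R) ring. The site selectivity needed (C7a, not C7) is secured by the para activation and by the tether, which cannot reach C7 without strain, and the primary oxygen, which could close an isomeric five-membered ring on the same carbon, is blocked as the trityl ether. Addition of the alkoxide to the formyl group or to the C–H positions ortho to it is reversible, and hydride transfer to the aldehyde can only occur between molecules, so high dilution and exclusion of air should favour the ring closure.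

Step 10
Reactants: 17 (2S,3R)-2-(4-benzyloxy-3,5-dimethoxyphenyl)-7-methoxy-3-(trityloxymethyl)-2,3-dihydro-1-benzofuran-5-carbaldehyde
Product: 18 methyl (E)-3-[(2S,3R)-2-(4-benzyloxy-3,5-dimethoxyphenyl)-7-methoxy-3-(trityloxymethyl)-2,3-dihydro-1-benzofuran-5-yl]prop-2-enoate
Conditions: (MeO)2P(O)CH2CO2Me, NaH, THF, 0 °C → rt
Reagents that add atoms: trimethyl phosphonoacetate, COC(=O)CP(=O)(OC)OC
Why: Horner–Wadsworth–Emmons olefination of the aromatic aldehyde should give the (E)-acrylate and adds the two missing side-chain carbons, the alkene geometry being of no consequence.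

Step 11
Reactants: 18 methyl (E)-3-[(2S,3R)-2-(4-benzyloxy-3,5-dimethoxyphenyl)-7-methoxy-3-(trityloxymethyl)-2,3-dihydro-1-benzofuran-5-yl]prop-2-enoate
Product: 19 methyl (E)-3-[(2S,3R)-2-(4-benzyloxy-3,5-dimethoxyphenyl)-3-(hydroxymethyl)-7-methoxy-2,3-dihydro-1-benzofuran-5-yl]prop-2-enoate
Conditions: TsOH·H2O (cat.), MeOH–CH2Cl2, rt
Reagents that add atoms: none
Why: Acid-catalysed solvolysis of the trityl ether (SN1, trityl cation trapped by methanol) is carried out while the phenol is still benzylated, so the benzylic C2–O1 bond is not activated toward quinone methide formation.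

Step 12
Reactants: 19 methyl (E)-3-[(2S,3R)-2-(4-benzyloxy-3,5-dimethoxyphenyl)-3-(hydroxymethyl)-7-methoxy-2,3-dihydro-1-benzofuran-5-yl]prop-2-enoate
Product: 20 methyl 3-[(2S,3R)-2-(4-hydroxy-3,5-dimethoxyphenyl)-3-(hydroxymethyl)-7-methoxy-2,3-dihydro-1-benzofuran-5-yl]propanoate
Conditions: H2 (1 atm), 10% Pd/C, EtOAc–MeOH, rt, stopped at full conversion
Reagents that add atoms: none
Why: Heterogeneous hydrogenation saturates the acrylate C=C bond and hydrogenolyses the primary benzyl aryl ether, which should be cleaved far faster than the hindered secondary benzylic C2–O1 bond of the ring.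

Step 13
Reactants: 20 methyl 3-[(2S,3R)-2-(4-hydroxy-3,5-dimethoxyphenyl)-3-(hydroxymethyl)-7-methoxy-2,3-dihydro-1-benzofuran-5-yl]propanoate
Product: 21 4-[(2S,3R)-3-(hydroxymethyl)-5-(3-hydroxypropyl)-7-methoxy-2,3-dihydro-1-benzofuran-2-yl]-2,6-dimethoxyphenol
Conditions: LiAlH4, THF, 0 °C → rt; aq Rochelle salt work-up
Reagents that add atoms: none
Why: Lithium aluminium hydride reduces the methyl ester to the primary alcohol while the phenol and the alcohol are carried as aluminates, which should give the target without affecting C2 or C3.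

**Compound list**
1 | 3-bromo-4,5-dimethoxybenzaldehyde (5-bromoveratraldehyde) | COc1cc(C=O)cc(Br)c1OC | starting material
2 | 2-(3-bromo-4,5-dimethoxyphenyl)-1,3-dioxolane | COc1cc(C2OCCO2)cc(Br)c1OC | intermediate
3 | ethyl 2-[5-(1,3-dioxolan-2-yl)-2,3-dimethoxyphenyl]acetate | CCOC(=O)Cc1cc(C2OCCO2)cc(OC)c1OC | intermediate
4 | 2-[5-(1,3-dioxolan-2-yl)-2,3-dimethoxyphenyl]acetic acid | OC(=O)Cc1cc(C2OCCO2)cc(OC)c1OC | intermediate
5 | (S)-4-benzyl-1,3-oxazolidin-2-one | O=C1N[C@@H](Cc2ccccc2)CO1 | starting material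
6 | mixed anhydride of acid 4 and pivalic acid (formed in the flask) | CC(C)(C)C(=O)OC(=O)Cc1cc(C2OCCO2)cc(OC)c1OC | intermediate
7 | (S)-4-benzyl-3-{2-[5-(1,3-dioxolan-2-yl)-2,3-dimethoxyphenyl]acetyl}-1,3-oxazolidin-2-one | O=C(Cc1cc(C2OCCO2)cc(OC)c1OC)N1[C@@H](Cc2ccccc2)COC1=O | intermediate
8 | syringaldehyde (4-hydroxy-3,5-dimethoxybenzaldehyde) | COc1cc(C=O)cc(OC)c1O | starting material
9 | 4-benzyloxy-3,5-dimethoxybenzaldehyde | COc1cc(C=O)cc(OC)c1OCc1ccccc1 | intermediate
10 | (Z)-dibutylboron enolate of imide 7 (formed in the flask) | CCCCB(CCCC)O/C(=C\c1cc(C2OCCO2)cc(OC)c1OC)N1[C@@H](Cc2ccccc2)COC1=O | intermediate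
11 | O-dibutylboryl aldolate of 12 (formed in the flask) | COc1cc([C@@H](OB(CCCC)CCCC)[C@@H](C(=O)N2[C@@H](Cc3ccccc3)COC2=O)c2cc(C3OCCO3)cc(OC)c2OC)cc(OC)c1OCc1ccccc1 | intermediate
12 | (S)-4-benzyl-3-[(2S,3S)-3-(4-benzyloxy-3,5-dimethoxyphenyl)-2-[5-(1,3-dioxolan-2-yl)-2,3-dimethoxyphenyl]-3-hydroxypropanoyl]-1,3-oxazolidin-2-one | COc1cc([C@@H](O)[C@@H](C(=O)N2[C@@H](Cc3ccccc3)COC2=O)c2cc(C3OCCO3)cc(OC)c2OC)cc(OC)c1OCc1ccccc1 | intermediate
13 | (1S,2R)-1-(4-benzyloxy-3,5-dimethoxyphenyl)-2-[5-(1,3-dioxolan-2-yl)-2,3-dimethoxyphenyl]propane-1,3-diol (formed in the flask) | COc1cc([C@@H](O)[C@@H](CO)c2cc(C3OCCO3)cc(OC)c2OC)cc(OC)c1OCc1ccccc1 | intermediate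
14 | 3-[(1S,2R)-1-(4-benzyloxy-3,5-dimethoxyphenyl)-1,3-dihydroxypropan-2-yl]-4,5-dimethoxybenzaldehyde | COc1cc([C@@H](O)[C@@H](CO)c2cc(C=O)cc(OC)c2OC)cc(OC)c1OCc1ccccc1 | intermediate
15 | 3-[(1S,2R)-1-(4-benzyloxy-3,5-dimethoxyphenyl)-1-hydroxy-3-(trityloxy)propan-2-yl]-4,5-dimethoxybenzaldehyde | COc1cc([C@@H](O)[C@@H](COC(c2ccccc2)(c2ccccc2)c2ccccc2)c2cc(C=O)cc(OC)c2OC)cc(OC)c1OCc1ccccc1 | intermediate
16 | potassium alkoxide of 15 (formed in the flask) | COc1cc([C@@H]([O-])[C@@H](COC(c2ccccc2)(c2ccccc2)c2ccccc2)c2cc(C=O)cc(OC)c2OC)cc(OC)c1OCc1ccccc1.[K+] | intermediate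
17 | (2S,3R)-2-(4-benzyloxy-3,5-dimethoxyphenyl)-7-methoxy-3-(trityloxymethyl)-2,3-dihydro-1-benzofuran-5-carbaldehyde | COc1cc([C@H]2Oc3c(OC)cc(C=O)cc3[C@@H]2COC(c2ccccc2)(c2ccccc2)c2ccccc2)cc(OC)c1OCc1ccccc1 | intermediate
18 | methyl (E)-3-[(2S,3R)-2-(4-benzyloxy-3,5-dimethoxyphenyl)-7-methoxy-3-(trityloxymethyl)-2,3-dihydro-1-benzofuran-5-yl]prop-2-enoate | COc1cc([C@H]2Oc3c(OC)cc(/C=C/C(=O)OC)cc3[C@@H]2COC(c2ccccc2)(c2ccccc2)c2ccccc2)cc(OC)c1OCc1ccccc1 | intermediate
19 | methyl (E)-3-[(2S,3R)-2-(4-benzyloxy-3,5-dimethoxyphenyl)-3-(hydroxymethyl)-7-methoxy-2,3-dihydro-1-benzofuran-5-yl]prop-2-enoate | COc1cc([C@H]2Oc3c(OC)cc(/C=C/C(=O)OC)cc3[C@@H]2CO)cc(OC)c1OCc1ccccc1 | intermediate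
20 | methyl 3-[(2S,3R)-2-(4-hydroxy-3,5-dimethoxyphenyl)-3-(hydroxymethyl)-7-methoxy-2,3-dihydro-1-benzofuran-5-yl]propanoate | COc1cc([C@H]2Oc3c(OC)cc(CCC(=O)OC)cc3[C@@H]2CO)cc(OC)c1O | intermediate
21 | 4-[(2S,3R)-3-(hydroxymethyl)-5-(3-hydroxypropyl)-7-methoxy-2,3-dihydro-1-benzofuran-2-yl]-2,6-dimethoxyphenol | COc1cc([C@H]2Oc3c(OC)cc(CCCO)cc3[C@@H]2CO)cc(OC)c1O | target

**Step count**
Total: 13 steps. Longest linear sequence: 12 steps (steps 1–4 and 6–13).

**Steps most likely to fail**

Step 9 (proposed new method). The alkoxide may fail to add to the electron-rich ring at a temperature the free aldehyde tolerates. Meanwhile the aldehyde may be consumed by intermolecular hydride transfer (Cannizzaro–Tishchenko with the released methoxide, or Oppenauer-type oxidation of the carbinol), or the reversible adducts at C4 and C6 may be oxidised by traces of air. The fallback uses known chemistry and closes O1–C2 instead of O1–C7a; it sets out from 15. Nucleophilic demethylation of the methyl ether para to the formyl group with LiCl in DMF at 140 °C (chloride SN2 at the methyl group, chloromethane escaping; the unactivated methyl ethers and the benzyl ether should remain) should give 3-[(1S,2R)-1-(4-benzyloxy-3,5-dimethoxyphenyl)-1-hydroxy-3-(trityloxy)propan-2-yl]-4-hydroxy-5-methoxybenzaldehyde F1. Treatment of F1 with BF3·OEt2 in CH2Cl2 at 0 °C should ionise the electron-rich benzylic alcohol. Capture of the cation by the neighbouring phenol should give the trans ring, controlled by the untouched C3 centre. The trityl ether is cleaved in the same operation, giving (2S,3R)-2-(4-benzyloxy-3,5-dimethoxyphenyl)-3-(hydroxymethyl)-7-methoxy-2,3-dihydro-1-benzofuran-5-carbaldehyde F2. Horner–Wadsworth–Emmons olefination of F2 with trimethyl phosphonoacetate (NaH, 2 equiv) comes back to the route at 19.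

Step 6. The aldol addition may reverse (aryl-stabilised enolate, electron-rich aldehyde) with loss of syn selectivity, or the boron triflate may ionise the dioxolane. The fallback replaces the aldol addition by acylation and chelation-controlled reduction; it sets out from 4 and 9. Acid 4 is coupled through mixed anhydride 6 with (R)-4-benzyl-1,3-oxazolidin-2-one to give (R)-4-benzyl-3-{2-[5-(1,3-dioxolan-2-yl)-2,3-dimethoxyphenyl]acetyl}-1,3-oxazolidin-2-one F3. The enantiomeric auxiliary is needed because the chelated lithium enolate is acylated on the face opposite to the one the boron enolate uses. Aldehyde 9 is oxidised (NaClO2, NaH2PO4, 2-methyl-2-butene) to 4-benzyloxy-3,5-dimethoxybenzoic acid F4, which oxalyl chloride converts into 4-benzyloxy-3,5-dimethoxybenzoyl chloride F5. The lithium enolate of F3 (LDA, THF, −78 °C) is acylated with F5 to give (R)-4-benzyl-3-[(2S)-3-(4-benzyloxy-3,5-dimethoxyphenyl)-2-[5-(1,3-dioxolan-2-yl)-2,3-dimethoxyphenyl]-3-oxopropanoyl]-1,3-oxazolidin-2-one F6. Zn(BH4)2 (CH2Cl2–Et2O, −20 °C) should reduce F6 through the zinc chelate to the syn alcohol (R)-4-benzyl-3-[(2S,3S)-3-(4-benzyloxy-3,5-dimethoxyphenyl)-2-[5-(1,3-dioxolan-2-yl)-2,3-dimethoxyphenyl]-3-hydroxypropanoyl]-1,3-oxazolidin-2-one F7, the auxiliary epimer of 12. Lithium borohydride cleavage of F7 gives diol acetal 13, and the acidic work-up of step 7 comes back to the route at 14.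

Step 7. The basic hydride may cause retro-aldol cleavage or epimerisation at the α-aryl carbon, hydride may attack the ring carbonyl of the auxiliary, or the aldehyde may be reduced if hydride outlasts the acetal during the acidic work-up. The fallback removes the auxiliary by hydrolysis and then reduces the acid; it sets out from 12. LiOH/H2O2 (THF–H2O, 0 °C) should cleave the exocyclic acyl group to give (2S,3S)-3-(4-benzyloxy-3,5-dimethoxyphenyl)-2-[5-(1,3-dioxolan-2-yl)-2,3-dimethoxyphenyl]-3-hydroxypropanoic acid F8 and release 5. BH3·THF (0 °C → rt) reduces the carboxylic acid to diol acetal 13, which is isolated and hydrolysed with 1 M HCl in THF to come back to the route at 14.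

**Further compounds**
F1 | step 9 | 3-[(1S,2R)-1-(4-benzyloxy-3,5-dimethoxyphenyl)-1-hydroxy-3-(trityloxy)propan-2-yl]-4-hydroxy-5-methoxybenzaldehyde | COc1cc([C@@H](O)[C@@H](COC(c2ccccc2)(c2ccccc2)c2ccccc2)c2cc(C=O)cc(OC)c2O)cc(OC)c1OCc1ccccc1
F2 | step 9 | (2S,3R)-2-(4-benzyloxy-3,5-dimethoxyphenyl)-3-(hydroxymethyl)-7-methoxy-2,3-dihydro-1-benzofuran-5-carbaldehyde | COc1cc([C@H]2Oc3c(OC)cc(C=O)cc3[C@@H]2CO)cc(OC)c1OCc1ccccc1
F3 | step 6 | (R)-4-benzyl-3-{2-[5-(1,3-dioxolan-2-yl)-2,3-dimethoxyphenyl]acetyl}-1,3-oxazolidin-2-one | O=C(Cc1cc(C2OCCO2)cc(OC)c1OC)N1[C@H](Cc2ccccc2)COC1=O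
F4 | step 6 | 4-benzyloxy-3,5-dimethoxybenzoic acid | COc1cc(C(=O)O)cc(OC)c1OCc1ccccc1
F5 | step 6 | 4-benzyloxy-3,5-dimethoxybenzoyl chloride | COc1cc(C(=O)Cl)cc(OC)c1OCc1ccccc1
F6 | step 6 | (R)-4-benzyl-3-[(2S)-3-(4-benzyloxy-3,5-dimethoxyphenyl)-2-[5-(1,3-dioxolan-2-yl)-2,3-dimethoxyphenyl]-3-oxopropanoyl]-1,3-oxazolidin-2-one | COc1cc(C(=O)[C@@H](C(=O)N2[C@H](Cc3ccccc3)COC2=O)c2cc(C3OCCO3)cc(OC)c2OC)cc(OC)c1OCc1ccccc1
F7 | step 6 | (R)-4-benzyl-3-[(2S,3S)-3-(4-benzyloxy-3,5-dimethoxyphenyl)-2-[5-(1,3-dioxolan-2-yl)-2,3-dimethoxyphenyl]-3-hydroxypropanoyl]-1,3-oxazolidin-2-one | COc1cc([C@@H](O)[C@@H](C(=O)N2[C@H](Cc3ccccc3)COC2=O)c2cc(C3OCCO3)cc(OC)c2OC)cc(OC)c1OCc1ccccc1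
F8 | step 7 | (2S,3S)-3-(4-benzyloxy-3,5-dimethoxyphenyl)-2-[5-(1,3-dioxolan-2-yl)-2,3-dimethoxyphenyl]-3-hydroxypropanoic acid | COc1cc([C@@H](O)[C@@H](C(=O)O)c2cc(C3OCCO3)cc(OC)c2OC)cc(OC)c1OCc1ccccc1
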